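## Structural features

The target is a resveratrol trimer built from two 2,3-diaryl-2,3-dihydrobenzofurans. The outer unit is numbered O1, C2, C3, C3a to C7a (benzene ring A, dihydrofuran ring B) and the inner one O1′, C2′, C3′, C3a′ to C7a′ (benzene ring C, dihydrofuran ring D). The two bicycles are joined by one sp3–sp2 bond, C3–C4′. Ring A carries an (E)-3,5-dihydroxystyryl group at C5 (para to O1), C2 and C2′ each carry a 4-hydroxyphenyl group, C3′ carries a 3,5-dihydroxyphenyl group and C6′ a hydroxyl. The four stereocentres form two adjacent pairs, C2/C3 and C2′/C3′, each trans and all four S; only the C3–C4′ bond links the pairs, so each pair needs its own source of absolute configuration. Fragile points are the seven free phenols (air, base), the benzylic bonds C2–O1 and C2′–O1′ (each para to an oxygen on its aryl group, so easily ionised by acid), and the electron-rich stilbene (isomerised by light; in acid it can be protonated and trapped by ring C). The real difficulty is the C3–C4′ bond: it lies between the C2 aryl group and the C3′ aryl group, and C4′ is meta to both oxygens of ring C, where no electrophilic substitution will go. The key step uses the fact that rings C and D, with O1′, the C2′ aryl group in its natural configuration and the C6′ oxygen, are the ring-contracted skeleton of (S)-naringenin: flavanone C4a becomes C3a′, C3 becomes C3′, the carbonyl carbon is pushed out as a carboxyl on C3′ (a radical precursor), and the chelated 5-hydroxyl marks C4′.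

## Logic of the disconnections

31 to 30. The seven O–CH2 acetal bonds are "cut" (retro-protection). Free phenols would not survive the organometallic, radical and basic steps, and one kind of acetal allows one final unmasking. The demand on the forward step is a cleavage without acid strong enough to ionise C2–O1 or C2′–O1′ or to protonate the stilbene.

30 to 18 and 29. The C3–C4′ bond is cut. This is the most convergent cut: it gives two halves of similar size, each with one stereo pair. C3 is seen as a radical from a carboxylate, C4′ as an aryl iodide. The forward step must be cross-selective at near-equal stoichiometry, must not pass through a C3 organometallic (it would expel the ring B aryloxide), must tolerate the stilbene, and must deliver the aryl group trans to the C2 aryl group.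

18 to 16. The carbon–iodine bond at C4′ is traced back to the carbon–oxygen bond of a triflate, because oxygen is what the chiral-pool precursor offers at this position. The exchange must be ipso-specific on a molecule whose other ring positions are strongly activated towards electrophiles; this is why it runs through tin and not through an electrophilic halodeboronation.

16 to 9 and 11. The C3′–aryl bond is cut. The carboxyl that the ring contraction leaves on C3′ is exactly a radical precursor, and 11 is a simple aryl donor. The forward step must leave the triflate alone and place the aryl group trans to the C2′ aryl group.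

9 to 8 to 5. After the ester is put back, the C3′–C3a′ bond is cut in the retro-Wolff sense: ring D is re-expanded to a pyranone and the ester carbon returns into the ring as the C4 carbonyl. This turns the inner core into a derivative of a natural flavanone that already holds O1′, C2′ with its aryl group, and the ring C oxygens. The forward step must lose N2 without carbene side reactions, trap the ketene, and leave C2 untouched.

5 to 3 to 2 to 1. The C3=N2 bond, the O–S bond of the triflate and two O–CH2 bonds are removed. The chelated hydroxyl is the only one that can be told apart, so the two free phenols are capped first and the third is triflated. Every step must avoid the reversible opening of the pyranone that racemises C2.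

29 to 28 to 27 to 26 and 12. The acyl–O–N bond and then the C5–vinyl bond are cut. Placing the stilbene before the union means no aryl bromide competes with the aryl iodide in the nickel step. The forward arylation must be E-selective and terminal.

26 to 24 to 23 to 22 and 20; 22 from 21, 20 from 19. The C2–C3 bond is cut as a carbene insertion into a benzylic C–H bond, then the C=N2 bond and the benzylic O–CH2 bond. This sets C2 by a chiral catalyst on a small fragment and leaves C3 to thermodynamic control. The demand is high enantioselectivity in the insertion and a clean cis-to-trans epimerisation.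

11 and 12 to 10. Two O–CH2 bonds and one aryl–vinyl bond are cut, so one bromoresorcinol supplies both 3,5-dioxygenated rings.

## Other disconnections considered

Alternative 1: The cut is the C3a′–C4′ bond, and with it all of ring C, which is unravelled to a polyketide-type chain on C3 of a finished ring A/B unit.
- Forward key step: the trioxoheptanoate A1, whose C7 ketone is bonded to C3, would be treated with KOH in methanol. The C2 carbanion attacks the C7 ketone, water is lost and enolisation gives the resorcylate A2, whose ester carbon is the future C3′ and whose ortho hydroxyl is the future O1′.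
- In favour: the crowded C3–C4′ bond never has to be made by a coupling, since it begins as the C3–acyl bond of an ester such as 26. On this point the alternative is better than the chosen plan, whose step 18 is its weakest link. The oxygen pattern of ring C is fixed by the chain, and the cascade needs neither light nor a diazo compound, so operationally it is at least the equal of the Wolff step.
- Against: A2 has no ring D. C2′ and C3′ with their aryl groups would have to be built afterwards, and their absolute configuration set without real help from the remote C2/C3 pair, so a second asymmetric step or a separation is needed. A1 is a sensitive poly-β-carbonyl compound (Claisen-type closure and pyranone formation compete), and its acidic C3–H invites β-elimination of the ring B aryloxide under KOH.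
- Comparison: the chosen plan takes C2′ from the chiral pool and makes C3′ functional in the same step that closes ring D. In steps the alternative is clearly longer: two or three to A1, one to A2 and an estimated six or more to finish ring D, against four steps from 1 to 8.

Alternative 2: The cut removes both aryl groups of ring D at once (the C3′–aryl and C2′–aryl bonds), leaving a flat benzofuran.
- Forward key step: benzofuran A3 would be lithiated at C2′ with n-BuLi and combined with aryl boronate A4 to a boron-ate complex. With Pd(OAc)2, a chiral ferrocenyl bisphosphine and aryl triflate A5, the aryl–palladium species (divalent palladium) attacks C3′ while the aryl group on boron shifts to C2′ on the opposite face. This dearomatises the furan and gives A6, with the boronate on C2′ cis to the C3′ aryl group.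
- In favour: two skeletal bonds and both inner stereocentres arise in one catalytic step from three achiral pieces. That is better than the chosen key step, which makes one skeletal bond and a C3′ centre that is later reset. The configuration comes from a ligand available in both hands and not from a flavanone that racemises easily, which is also better.
- Against: the aryl group must be delivered to C3′ right beside the C4′ acetal, the most hindered position of A3, and a benzofuran dearomatises less readily than the indoles for which this chemistry is best established. The tertiary, benzylic, α-oxygenated boronate of A6 must then be replaced by hydrogen with retention; a partly ionic protodeboronation would scramble C2′. A3 is not commercial, and the C4′ acetal still has to become the whole of ring A/B.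
- Comparison: mechanistically both plans are well founded (1,2-metallate shift versus 1,2-aryl shift). Step economy is about equal up to the inner diaryl core but worse afterwards, because 18 is ready for a one-step union while A6 needs protodeboronation, acetal hydrolysis and a ring B construction.

Alternative 3: The cut is the pair O1–C2 and C2–C3, a formal [4+1] disconnection of ring B into an ortho-quinone methide (C3, C3a, C7a, O1) and a one-carbon ylide (C2 with its aryl group).
- Forward key step: Cs2CO3 would expel sulfinate from the phenolic sulfone A7 to give the quinone methide. A benzylic sulfonium ylide from a chiral sulfide would add to its exocyclic carbon (C2–C3), and the phenoxide would displace the sulfide in a 5-exo-tet closure (O1–C2) to give A8, which is the same compound as 30.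
- In favour: ring B and both its stereocentres arise in one mild step on the finished inner core, and the end game is identical to the chosen one (equal). No radical cross-coupling and no separate synthesis of 29 are needed. The C3–C4′ bond would be made earlier by a simple carbonyl addition, which is sterically better than step 18.
- Against: the plan is linear at its most expensive point. The inner core must be carried through formylation at C4′, addition of the ring A aryl group, sulfinate exchange and the annulation, where the chosen plan spends one convergent step. The chiral ylide must impose C2 against the resident chirality of the bulky inner core on the prochiral carbon, so a mismatched pairing is possible, and the chiral sulfonium salt is stoichiometric.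
- Comparison: here ring B closes by addition then substitution on the full molecule; in the chosen plan it closes by carbene C–H insertion on a small fragment where the catalyst alone decides. This alternative does not compete with the ring contraction, since it could take its inner core from 16. Total step counts are about equal.

Key step: step 4

Remarks on the chemistry (assumptions):
- (S)-Naringenin is taken as the single enantiomer; its enantiomeric purity is to be followed by chiral HPLC at 2 and at 8.
- For step 14 the R antipode of the rhodium catalyst is assumed to lead to the 2S series. This sense of induction is not certain. If the first batch of 26 shows the opposite sense (anomalous dispersion of bromine), the S antipode is used.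
- The trans configuration that DBU sets at C3′ in 8 only serves to carry one diastereomer through steps 4 and 5; C3′ becomes planar and is set again in step 8.

## Route

Step 1
Reactants: 1 (S)-naringenin
Product: 2 (2S)-5-hydroxy-7-(methoxymethoxy)-2-[4-(methoxymethoxy)phenyl]chroman-4-one
Conditions: MOMCl (2.3 equiv), i-Pr2NEt (3 equiv, added last), CH2Cl2/THF, 0 °C
Reagents that add atoms: chloromethyl methyl ether, COCCl
Why: O-alkylation of the 7- and 4′-phenols with an α-chloro ether; the 5-hydroxyl is hydrogen-bonded to the C4 carbonyl and is left. The amine is added last and cold so that little free 4′-phenoxide, the species that opens the pyranone and would racemise C2, is present; capping the 4′-oxygen closes that pathway for all later steps.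

Step 2
Reactants: 2 (2S)-5-hydroxy-7-(methoxymethoxy)-2-[4-(methoxymethoxy)phenyl]chroman-4-one
Product: 3 (2S)-7-(methoxymethoxy)-2-[4-(methoxymethoxy)phenyl]-4-oxochroman-5-yl trifluoromethanesulfonate
Conditions: Tf2O (1.2 equiv), pyridine (3 equiv), CH2Cl2, −20 to 0 °C
Reagents that add atoms: trifluoromethanesulfonic anhydride, O=S(=O)(OS(=O)(=O)C(F)(F)F)C(F)(F)F
Why: O-sulfonylation of the chelated phenol; pyridine is too weak a base to enolise C3, so C2 is untouched. The triflate marks the future C4′ and removes the acidic proton before the enolate step.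

Step 3
Reactants: 3 (2S)-7-(methoxymethoxy)-2-[4-(methoxymethoxy)phenyl]-4-oxochroman-5-yl trifluoromethanesulfonate
Product: 5 (2R)-3-diazo-7-(methoxymethoxy)-2-[4-(methoxymethoxy)phenyl]-4-oxochroman-5-yl trifluoromethanesulfonate (R only by the sequence rule; same spatial arrangement as in 3), via trifluoroacetyl ketone 4 (not isolated)
Conditions: LiN(SiMe3)2 (1.1 equiv), THF, −78 °C; CF3CO2CH2CF3 (1.3 equiv), −78 °C; cold dilute HCl work-up; then p-ABSA (1.5 equiv), Et3N (1.5 equiv), H2O (1 equiv), MeCN, rt, dark
Reagents that add atoms: 4-acetamidobenzenesulfonyl azide, CC(=O)Nc1ccc(cc1)S(=O)(=O)N=[N+]=[N-] (the two terminal nitrogens); 2,2,2-trifluoroethyl trifluoroacetate, FC(F)(F)COC(=O)C(F)(F)F (trifluoroacetyl group, held only in 4)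
Why: Detrifluoroacetylative (Regitz-type) diazo transfer: the kinetic lithium enolate is acylated at once to the 1,3-diketone 4, whose stabilised enolate adds to the sulfonyl azide and fragments to the diazo ketone and the N-trifluoroacetyl sulfonamide. The short-lived cold enolate limits retro-oxa-Michael opening, and p-ABSA is the less hazardous azide.

Step 4
Reactants: 5 (2R)-3-diazo-7-(methoxymethoxy)-2-[4-(methoxymethoxy)phenyl]-4-oxochroman-5-yl trifluoromethanesulfonate
Product: 8 methyl (2S,3S)-6-(methoxymethoxy)-2-[4-(methoxymethoxy)phenyl]-4-(trifluoromethanesulfonyloxy)-2,3-dihydrobenzofuran-3-carboxylate (trans), via ketene 6 (not isolated), via cis ester 7 (not isolated)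
Conditions: hν (365 nm LED, flow or Pyrex vessel), degassed MeOH/THF (4:1), 0 °C; then DBU (1 equiv), rt
Reagents that add atoms: methanol, CO
Why: Photochemical Wolff rearrangement: excitation of the diazo ketone expels N2, and because the ring holds the C=O and C=N2 units s-cis, loss of N2 is concerted with the 1,2-shift of the ring C carbon C3a′ from the carbonyl carbon to the diazo carbon, so a free carbene (and with it the 1,2-hydrogen shift from C2′ to a flavone, or O–H insertion into methanol) is largely bypassed. The shift forms the C3′–C3a′ bond and makes ring D by contraction of the six-membered pyranone to a five-membered ring, not by an end-to-end cyclisation; the extruded carbonyl carbon becomes the exocyclic ketene 6 on C3′, which methanol traps as the methyl ester. The closest known reaction type is the photochemical ring contraction of cyclic α-diazo ketones, including 3-diazochroman-4-ones to 2,3-dihydrobenzofuran-3-carboxylates. C2′ is a spectator: the diazo carbon carries no hydrogen, and the later ester enolate could open ring D only by a disfavoured reverse 5-endo process, so the naringenin configuration is carried over. C3′ is set by protonation: the ester enol is protonated mainly anti to the C2′ aryl group (cis ester 7), and DBU then equilibrates through the ester enolate to the trans ester 8 under control of the C2′ aryl group. The step needs light that the diazo ketone absorbs and the aryl triflate does not (365 nm); triflate and MOM ethers are inert to methanol and DBU at room temperature.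

Step 5
Reactants: 8 methyl (2S,3S)-6-(methoxymethoxy)-2-[4-(methoxymethoxy)phenyl]-4-(trifluoromethanesulfonyloxy)-2,3-dihydrobenzofuran-3-carboxylate
Product: 9 (2S,3S)-6-(methoxymethoxy)-2-[4-(methoxymethoxy)phenyl]-4-(trifluoromethanesulfonyloxy)-2,3-dihydrobenzofuran-3-carboxylic acid
Conditions: LiOH (3 equiv), THF/MeOH/H2O, 0 °C to rt; cold dilute HCl to pH 3
Reagents that add atoms: water, O (delivered as LiOH)
Why: Saponification by acyl–oxygen cleavage; aryl triflates and MOM ethers tolerate cold aqueous LiOH, and any epimerisation at C3′ is harmless because this centre is reset in step 8.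

Step 6
Reactants: 10 5-bromoresorcinol
Product: 11 1-bromo-3,5-bis(methoxymethoxy)benzene
Conditions: MOMCl (2.5 equiv), i-Pr2NEt (3 equiv), CH2Cl2, 0 °C to rt
Reagents that add atoms: chloromethyl methyl ether, COCCl
Why: O-alkylation of both phenols; the product is the common source of the C3′ aryl group and of the styrene.

Step 7
Reactants: 11 1-bromo-3,5-bis(methoxymethoxy)benzene
Product: 12 1,3-bis(methoxymethoxy)-5-vinylbenzene
Conditions: vinyl-B(pin) (1.3 equiv), Pd(dppf)Cl2 (3 mol %), K2CO3, 1,4-dioxane/H2O, 80 °C
Reagents that add atoms: vinylboronic acid pinacol ester, C=CB1OC(C)(C)C(C)(C)O1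
Why: Suzuki–Miyaura vinylation of the aryl bromide; MOM ethers are inert to aqueous carbonate.

Step 8
Reactants: 9 (2S,3S)-6-(methoxymethoxy)-2-[4-(methoxymethoxy)phenyl]-4-(trifluoromethanesulfonyloxy)-2,3-dihydrobenzofuran-3-carboxylic acid; 11 1-bromo-3,5-bis(methoxymethoxy)benzene
Product: 16 (2S,3S)-3-[3,5-bis(methoxymethoxy)phenyl]-6-(methoxymethoxy)-2-[4-(methoxymethoxy)phenyl]-2,3-dihydrobenzofuran-4-yl trifluoromethanesulfonate (trans), via N-acyloxyphthalimide 13 (not isolated), via aryl Grignard 14 (not isolated), via diarylzinc 15 (not isolated)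
Conditions: (a) 9, N-hydroxyphthalimide, N,N′-diisopropylcarbodiimide, DMAP (cat.), CH2Cl2, rt; filter, concentrate; (b) 11, Mg, THF, 40 °C; ZnCl2 (0.5 equiv), rt; (c) Fe(acac)3 (20 mol %), dppBz [1,2-bis(diphenylphosphino)benzene] (24 mol %), THF/toluene, rt
Reagents that add atoms: N-hydroxyphthalimide, O=C1c2ccccc2C(=O)N1O (held only in 13); magnesium, [Mg] (held only in 14); zinc chloride, Cl[Zn]Cl (zinc, held only in 15); 16 itself is built from 9 and 11 alone
Why: Iron-catalysed decarboxylative Negishi-type arylation of a redox-active ester: single-electron reduction of 13 releases CO2 and phthalimide anion and leaves the C3′ benzylic radical, which is arylated from the iron–aryl species. The aryl group enters anti to the C2′ aryl group, so the trans (3S) centre is set by 1,2-induction, and the iron catalyst has no ready entry into the aryl C–O bond of the triflate.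

Step 9
Reactants: 16 (2S,3S)-3-[3,5-bis(methoxymethoxy)phenyl]-6-(methoxymethoxy)-2-[4-(methoxymethoxy)phenyl]-2,3-dihydrobenzofuran-4-yl trifluoromethanesulfonate
Product: 18 (2S,3S)-3-[3,5-bis(methoxymethoxy)phenyl]-4-iodo-6-(methoxymethoxy)-2-[4-(methoxymethoxy)phenyl]-2,3-dihydrobenzofuran (trans), via arylstannane 17 (not isolated)
Conditions: (Bu3Sn)2 (1.5 equiv), Pd(PPh3)4 (10 mol %), LiCl (5 equiv), 1,4-dioxane, 100 °C; filter, CH2Cl2; iodine (I2), 0 °C; aq. Na2S2O3
Reagents that add atoms: iodine, II; hexabutylditin, CCCC[Sn](CCCC)(CCCC)[Sn](CCCC)(CCCC)CCCC (tin, held only in 17)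
Why: Palladium-catalysed stannylation of the aryl triflate (oxidative addition to zerovalent palladium, Sn–Sn transmetalation, reductive elimination) followed by ipso-iododestannylation. Iodine alone attacks the C–Sn bond far faster than the activated ring C–H positions, which is why an electrophilic halodeboronation is avoided; tin residues are handled as toxic waste.

Step 10
Reactants: 19 4-hydroxybenzyl alcohol
Product: 20 [4-(methoxymethoxy)phenyl]methanol
Conditions: MOMCl (1.05 equiv), K2CO3, acetone, 0 °C to rt
Reagents that add atoms: chloromethyl methyl ether, COCCl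
Why: Chemoselective O-alkylation: carbonate ionises only the phenol (the benzylic alcohol is about five pK units less acidic), so one equivalent of MOMCl caps the phenol.

Step 11
Reactants: 21 2-(5-bromo-2-hydroxyphenyl)acetic acid
Product: 22 methyl 2-(5-bromo-2-hydroxyphenyl)acetate
Conditions: MeOH, H2SO4 (cat.), reflux
Reagents that add atoms: methanol, CO
Why: Fischer esterification; the excess methanol also opens any lactone formed from the ortho-hydroxy acid.

Step 12
Reactants: 22 methyl 2-(5-bromo-2-hydroxyphenyl)acetate; 20 [4-(methoxymethoxy)phenyl]methanol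
Product: 23 methyl 2-(5-bromo-2-{[4-(methoxymethoxy)benzyl]oxy}phenyl)acetate
Conditions: PPh3, DIAD, THF, 0 °C to rt
Reagents that add atoms: none
Why: Mitsunobu etherification of the phenol with the primary benzylic alcohol; it avoids the unstable 4-alkoxybenzyl halide.

Step 13
Reactants: 23 methyl 2-(5-bromo-2-{[4-(methoxymethoxy)benzyl]oxy}phenyl)acetate
Product: 24 methyl 2-(5-bromo-2-{[4-(methoxymethoxy)benzyl]oxy}phenyl)-2-diazoacetate
Conditions: p-ABSA (1.3 equiv), DBU (1.5 equiv), MeCN, 0 °C to rt
Reagents that add atoms: 4-acetamidobenzenesulfonyl azide, CC(=O)Nc1ccc(cc1)S(=O)(=O)N=[N+]=[N-]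
Why: Regitz diazo transfer to an arylacetate: DBU deprotonates the benzylic CH2 and the enolate takes the two terminal nitrogens of the sulfonyl azide.

Step 14
Reactants: 24 methyl 2-(5-bromo-2-{[4-(methoxymethoxy)benzyl]oxy}phenyl)-2-diazoacetate
Product: 26 methyl (2S,3S)-5-bromo-2-[4-(methoxymethoxy)phenyl]-2,3-dihydrobenzofuran-3-carboxylate (trans), via cis ester 25 (not isolated)
Conditions: Rh2(R-PTTL)4 (PTTL = N-phthaloyl-tert-leucinate, 1 mol %), toluene, −78 °C; then DBU (0.3 equiv), rt
Reagents that add atoms: none
Why: Enantioselective intramolecular 1,5 C–H insertion of a divalent-rhodium donor/acceptor carbene into the benzylic ether C–H bond (activated by the ether oxygen and the 4-alkoxyphenyl group) forms C2–C3 and ring B. The chiral carboxylate ligands select one enantiotopic hydrogen and so fix C2, giving the cis ester 25; DBU then epimerises C3 through the ester enolate to the trans ester without touching C2.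

Step 15
Reactants: 26 methyl (2S,3S)-5-bromo-2-[4-(methoxymethoxy)phenyl]-2,3-dihydrobenzofuran-3-carboxylate; 12 1,3-bis(methoxymethoxy)-5-vinylbenzene
Product: 27 methyl (2S,3S)-5-{(E)-2-[3,5-bis(methoxymethoxy)phenyl]ethenyl}-2-[4-(methoxymethoxy)phenyl]-2,3-dihydrobenzofuran-3-carboxylate
Conditions: Pd2(dba)3 (2.5 mol %), [HP(t-Bu)3]BF4 (10 mol %), Cy2NMe (1.5 equiv), 1,4-dioxane, 80 °C, dark
Reagents that add atoms: none
Why: Mizoroki–Heck reaction: migratory insertion places the aryl group on the terminal carbon of the styrene and syn β-hydride elimination gives the E-stilbene. It is done before the fragment union so that no aryl bromide competes later.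

Step 16
Reactants: 27 methyl (2S,3S)-5-{(E)-2-[3,5-bis(methoxymethoxy)phenyl]ethenyl}-2-[4-(methoxymethoxy)phenyl]-2,3-dihydrobenzofuran-3-carboxylate
Product: 28 (2S,3S)-5-{(E)-2-[3,5-bis(methoxymethoxy)phenyl]ethenyl}-2-[4-(methoxymethoxy)phenyl]-2,3-dihydrobenzofuran-3-carboxylic acid
Conditions: LiOH, THF/MeOH/H2O, rt; cold dilute HCl to pH 3
Reagents that add atoms: water, O (delivered as LiOH)
Why: Saponification; the trans acid is the thermodynamic one and C2 cannot epimerise under these conditions.

Step 17
Reactants: 28 (2S,3S)-5-{(E)-2-[3,5-bis(methoxymethoxy)phenyl]ethenyl}-2-[4-(methoxymethoxy)phenyl]-2,3-dihydrobenzofuran-3-carboxylic acid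
Product: 29 1,3-dioxoisoindolin-2-yl (2S,3S)-5-{(E)-2-[3,5-bis(methoxymethoxy)phenyl]ethenyl}-2-[4-(methoxymethoxy)phenyl]-2,3-dihydrobenzofuran-3-carboxylate
Conditions: N-hydroxyphthalimide, N,N′-diisopropylcarbodiimide, DMAP (10 mol %), CH2Cl2, rt
Reagents that add atoms: N-hydroxyphthalimide, O=C1c2ccccc2C(=O)N1O
Why: Carbodiimide esterification to the N-acyloxyphthalimide (redox-active ester), isolated here because the union needs clean stoichiometry.

Step 18
Reactants: 18 (2S,3S)-3-[3,5-bis(methoxymethoxy)phenyl]-4-iodo-6-(methoxymethoxy)-2-[4-(methoxymethoxy)phenyl]-2,3-dihydrobenzofuran; 29 1,3-dioxoisoindolin-2-yl (2S,3S)-5-{(E)-2-[3,5-bis(methoxymethoxy)phenyl]ethenyl}-2-[4-(methoxymethoxy)phenyl]-2,3-dihydrobenzofuran-3-carboxylate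
Product: 30 heptakis(methoxymethyl) ether of trans-diptoindonesin B
Conditions: NiBr2(dme) (10 mol %), dtbbpy [4,4′-di-tert-butyl-2,2′-bipyridine] (10 mol %), Zn dust (2 equiv), DMA, rt, dark; 18 (1.0 equiv), 29 (1.3 equiv)
Reagents that add atoms: none
Why: Nickel-catalysed decarboxylative reductive cross-electrophile coupling: zerovalent nickel inserts into the aryl iodide, reduction of 29 releases CO2 and phthalimide anion and leaves the C3 benzylic radical, which the aryl–nickel species captures before reductive elimination from trivalent nickel forms C3–C4′. The C2 aryl group shields one face, so the inner aryl group is delivered trans (3S); a radical at C3, unlike an organometallic, does not expel the ring B aryloxide.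

Step 19
Reactants: 30 heptakis(methoxymethyl) ether of trans-diptoindonesin B
Product: 31 trans-diptoindonesin B
Conditions: TMSOTf (14 equiv), 2,2′-bipyridyl (21 equiv), MeCN, 0 °C to rt; then H2O, rt; argon, dark
Reagents that add atoms: none
Why: Silyl triflate/2,2′-bipyridyl cleavage of aromatic MOM ethers: the buffered silyl triflate passes each methoxymethyl group to the pyridine nitrogen and leaves aryl silyl ethers, which water hydrolyses. No free acid strong enough to ionise C2–O1 or C2′–O1′ or to protonate the stilbene is present.

## Compound list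

1 | (S)-naringenin, (2S)-5,7-dihydroxy-2-(4-hydroxyphenyl)chroman-4-one | Oc1cc(O)cc2c1C(=O)C[C@@H](c1ccc(O)cc1)O2 | starting material
2 | (2S)-5-hydroxy-7-(methoxymethoxy)-2-[4-(methoxymethoxy)phenyl]chroman-4-one | Oc1cc(OCOC)cc2c1C(=O)C[C@@H](c1ccc(OCOC)cc1)O2 | intermediate
3 | (2S)-7-(methoxymethoxy)-2-[4-(methoxymethoxy)phenyl]-4-oxochroman-5-yl trifluoromethanesulfonate | FC(F)(F)S(=O)(=O)Oc1cc(OCOC)cc2c1C(=O)C[C@@H](c1ccc(OCOC)cc1)O2 | intermediate
4 | 3-(trifluoroacetyl) derivative of 3 (C2 as in 3; C3 undefined, keto–enol mixture) | FC(F)(F)S(=O)(=O)Oc1cc(OCOC)cc2c1C(=O)C(C(=O)C(F)(F)F)[C@@H](c1ccc(OCOC)cc1)O2 | intermediate (not isolated)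
5 | (2R)-3-diazo-7-(methoxymethoxy)-2-[4-(methoxymethoxy)phenyl]-4-oxochroman-5-yl trifluoromethanesulfonate | FC(F)(F)S(=O)(=O)Oc1cc(OCOC)cc2c1C(=O)C(=[N+]=[N-])[C@@H](c1ccc(OCOC)cc1)O2 | intermediate
6 | 6-(methoxymethoxy)-2-[4-(methoxymethoxy)phenyl]-3-(oxomethylidene)-2,3-dihydrobenzofuran-4-yl trifluoromethanesulfonate (ketene; C2 as in 8) | FC(F)(F)S(=O)(=O)Oc1cc(OCOC)cc2c1C(=C=O)[C@@H](c1ccc(OCOC)cc1)O2 | intermediate (not isolated)
7 | methyl (2S,3R)-6-(methoxymethoxy)-2-[4-(methoxymethoxy)phenyl]-4-(trifluoromethanesulfonyloxy)-2,3-dihydrobenzofuran-3-carboxylate (cis) | FC(F)(F)S(=O)(=O)Oc1cc(OCOC)cc2c1[C@@H](C(=O)OC)[C@@H](c1ccc(OCOC)cc1)O2 | intermediate (not isolated)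
8 | methyl (2S,3S)-6-(methoxymethoxy)-2-[4-(methoxymethoxy)phenyl]-4-(trifluoromethanesulfonyloxy)-2,3-dihydrobenzofuran-3-carboxylate (trans) | FC(F)(F)S(=O)(=O)Oc1cc(OCOC)cc2c1[C@H](C(=O)OC)[C@@H](c1ccc(OCOC)cc1)O2 | intermediate
9 | (2S,3S)-6-(methoxymethoxy)-2-[4-(methoxymethoxy)phenyl]-4-(trifluoromethanesulfonyloxy)-2,3-dihydrobenzofuran-3-carboxylic acid | FC(F)(F)S(=O)(=O)Oc1cc(OCOC)cc2c1[C@H](C(=O)O)[C@@H](c1ccc(OCOC)cc1)O2 | intermediate
10 | 5-bromoresorcinol | Oc1cc(O)cc(Br)c1 | starting material
11 | 1-bromo-3,5-bis(methoxymethoxy)benzene | COCOc1cc(Br)cc(OCOC)c1 | intermediate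
12 | 1,3-bis(methoxymethoxy)-5-vinylbenzene | C=Cc1cc(OCOC)cc(OCOC)c1 | intermediate
13 | 1,3-dioxoisoindolin-2-yl (2S,3S)-6-(methoxymethoxy)-2-[4-(methoxymethoxy)phenyl]-4-(trifluoromethanesulfonyloxy)-2,3-dihydrobenzofuran-3-carboxylate | FC(F)(F)S(=O)(=O)Oc1cc(OCOC)cc2c1[C@H](C(=O)ON3C(=O)c4ccccc4C3=O)[C@@H](c1ccc(OCOC)cc1)O2 | intermediate (not isolated)
14 | [3,5-bis(methoxymethoxy)phenyl]magnesium bromide | COCOc1cc([Mg]Br)cc(OCOC)c1 | intermediate (not isolated)
15 | bis[3,5-bis(methoxymethoxy)phenyl]zinc | COCOc1cc(OCOC)cc(c1)[Zn]c1cc(OCOC)cc(OCOC)c1 | intermediate (not isolated)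
16 | (2S,3S)-3-[3,5-bis(methoxymethoxy)phenyl]-6-(methoxymethoxy)-2-[4-(methoxymethoxy)phenyl]-2,3-dihydrobenzofuran-4-yl trifluoromethanesulfonate (trans) | FC(F)(F)S(=O)(=O)Oc1cc(OCOC)cc2c1[C@H](c1cc(OCOC)cc(OCOC)c1)[C@@H](c1ccc(OCOC)cc1)O2 | intermediate
17 | tributyl{(2S,3S)-3-[3,5-bis(methoxymethoxy)phenyl]-6-(methoxymethoxy)-2-[4-(methoxymethoxy)phenyl]-2,3-dihydrobenzofuran-4-yl}stannane | CCCC[Sn](CCCC)(CCCC)c1cc(OCOC)cc2c1[C@H](c1cc(OCOC)cc(OCOC)c1)[C@@H](c1ccc(OCOC)cc1)O2 | intermediate (not isolated)
18 | (2S,3S)-3-[3,5-bis(methoxymethoxy)phenyl]-4-iodo-6-(methoxymethoxy)-2-[4-(methoxymethoxy)phenyl]-2,3-dihydrobenzofuran (trans) | Ic1cc(OCOC)cc2c1[C@H](c1cc(OCOC)cc(OCOC)c1)[C@@H](c1ccc(OCOC)cc1)O2 | intermediate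
19 | 4-hydroxybenzyl alcohol | OCc1ccc(O)cc1 | starting material
20 | [4-(methoxymethoxy)phenyl]methanol | COCOc1ccc(CO)cc1 | intermediate
21 | 2-(5-bromo-2-hydroxyphenyl)acetic acid | OC(=O)Cc1cc(Br)ccc1O | starting material
22 | methyl 2-(5-bromo-2-hydroxyphenyl)acetate | COC(=O)Cc1cc(Br)ccc1O | intermediate
23 | methyl 2-(5-bromo-2-{[4-(methoxymethoxy)benzyl]oxy}phenyl)acetate | COC(=O)Cc1cc(Br)ccc1OCc1ccc(OCOC)cc1 | intermediate
24 | methyl 2-(5-bromo-2-{[4-(methoxymethoxy)benzyl]oxy}phenyl)-2-diazoacetate | COC(=O)C(=[N+]=[N-])c1cc(Br)ccc1OCc1ccc(OCOC)cc1 | intermediate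
25 | methyl (2S,3R)-5-bromo-2-[4-(methoxymethoxy)phenyl]-2,3-dihydrobenzofuran-3-carboxylate (cis) | COCOc1ccc([C@H]2Oc3ccc(Br)cc3[C@H]2C(=O)OC)cc1 | intermediate (not isolated)
26 | methyl (2S,3S)-5-bromo-2-[4-(methoxymethoxy)phenyl]-2,3-dihydrobenzofuran-3-carboxylate (trans) | COCOc1ccc([C@H]2Oc3ccc(Br)cc3[C@@H]2C(=O)OC)cc1 | intermediate
27 | methyl (2S,3S)-5-{(E)-2-[3,5-bis(methoxymethoxy)phenyl]ethenyl}-2-[4-(methoxymethoxy)phenyl]-2,3-dihydrobenzofuran-3-carboxylate | COCOc1ccc([C@H]2Oc3ccc(/C=C/c4cc(OCOC)cc(OCOC)c4)cc3[C@@H]2C(=O)OC)cc1 | intermediate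
28 | (2S,3S)-5-{(E)-2-[3,5-bis(methoxymethoxy)phenyl]ethenyl}-2-[4-(methoxymethoxy)phenyl]-2,3-dihydrobenzofuran-3-carboxylic acid | COCOc1ccc([C@H]2Oc3ccc(/C=C/c4cc(OCOC)cc(OCOC)c4)cc3[C@@H]2C(=O)O)cc1 | intermediate
29 | 1,3-dioxoisoindolin-2-yl (2S,3S)-5-{(E)-2-[3,5-bis(methoxymethoxy)phenyl]ethenyl}-2-[4-(methoxymethoxy)phenyl]-2,3-dihydrobenzofuran-3-carboxylate | COCOc1ccc([C@H]2Oc3ccc(/C=C/c4cc(OCOC)cc(OCOC)c4)cc3[C@@H]2C(=O)ON5C(=O)c6ccccc6C5=O)cc1 | intermediate
30 | heptakis(methoxymethyl) ether of trans-diptoindonesin B (2S,3S,2′S,3′S) | COCOc1ccc([C@H]2Oc3ccc(/C=C/c4cc(OCOC)cc(OCOC)c4)cc3[C@@H]2c2cc(OCOC)cc3c2[C@H](c2cc(OCOC)cc(OCOC)c2)[C@@H](c2ccc(OCOC)cc2)O3)cc1 | intermediate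
31 | trans-diptoindonesin B (2S,3S,2′S,3′S) | Oc1ccc([C@H]2Oc3ccc(/C=C/c4cc(O)cc(O)c4)cc3[C@@H]2c2cc(O)cc3c2[C@H](c2cc(O)cc(O)c2)[C@@H](c2ccc(O)cc2)O3)cc1 | target

## Step count and least certain steps

Total step count: 19. Longest linear sequence: 9 steps (from 1 through steps 1, 2, 3, 4, 5, 8, 9, 18, 19; the branch from 21 through steps 11 to 19 is equally long).

Step 4 (key step).
- What may go wrong: part of the excited diazo ketone could react as a free carbene (hydrogen shift from C2′ to a flavone-type product, O–H insertion into methanol); the triflate or the product could be photolysed on over-irradiation; the base equilibration could stop short of the trans ester.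
- Fallback: leave out the diazo compound and contract the pyranone oxidatively. Setting out from 3, PhI(OAc)2 (a trivalent iodine reagent) with catalytic H2SO4 in trimethyl orthoformate should convert the ketone into its enol ether, attack it at C3 and trigger the same 1,2-shift of the ring C carbon as iodobenzene leaves, giving the trans methyl ester directly. The acidic orthoformate medium is expected to exchange off the two MOM groups, so the crude product would be the diphenol methyl (2S,3S)-6-hydroxy-2-(4-hydroxyphenyl)-4-(trifluoromethanesulfonyloxy)-2,3-dihydrobenzofuran-3-carboxylate F1. This is protected again (MOMCl, i-Pr2NEt; safe now that C2′ no longer sits in a flavanone) to return to the route at 8.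

Step 18.
- What may go wrong: oxidative addition at the hindered aryl iodide may be slow, so that the benzylic radical dimerises, is reduced, or loses the C2 hydrogen and aromatises to the benzofuran; facial selectivity at C3 may be poor; the iodide may be reduced.
- Fallback: replace the reductive coupling by a redox-neutral Negishi-type decarboxylative arylation. Setting out from 18, iodine–lithium exchange (t-BuLi, THF, −78 °C) gives the aryllithium F2, ZnCl2 turns it into the arylzinc chloride F3, and NiCl2(dme)/4,4′-di-tert-butyl-2,2′-bipyridine couples F3 with 29 in THF/DMF at room temperature to return to the route at 30. The aryl group then reaches nickel by transmetalation, and no zinc metal is present to reduce 29 unproductively.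

Step 8.
- What may go wrong: loss of chemoselectivity (attack on the triflate), or sluggish capture of the hindered benzylic radical leading to reduction or dimerisation.
- Fallback: a reductive cross-electrophile coupling under nickel–bipyridine, which inserts into aryl iodides far faster than into aryl triflates. Setting out from 9 (converted to 13 and this time isolated) and from the Grignard reagent 14, which is quenched with iodine to 1-iodo-3,5-bis(methoxymethoxy)benzene F4, NiBr2(dme)/dtbbpy/Zn in DMA should join 13 and F4 and return to the route at 16.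

Step 3.
- What may go wrong: the lithium enolate may open by retro-oxa-Michael expulsion of the ring oxygen (loss of C2 configuration or of material), made easier by the electron-poor triflated ring; O-acylation may compete with C-acylation.
- Fallback: change the order so that the enolate is formed while the 5-oxygen is still a phenoxide, which makes the ring oxygen a much poorer leaving group. Setting out from 2, LiN(SiMe3)2 (2.2 equiv) gives the dianion and CF3CO2CH2CF3 gives 5-hydroxy-7-(methoxymethoxy)-2-[4-(methoxymethoxy)phenyl]-3-(trifluoroacetyl)chroman-4-one F5 (any aryl trifluoroacetate falls off on work-up). p-ABSA/Et3N then gives (2R)-3-diazo-5-hydroxy-7-(methoxymethoxy)-2-[4-(methoxymethoxy)phenyl]chroman-4-one F6, and PhNTf2 with Et3N and DMAP (no enolisable position is left) triflates the chelated phenol to return to the route at 5.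

Step 1.
- What may go wrong: partial racemisation of C2 by reversible opening of the pyranone through the 4′-phenoxide (quinone methide) or the chalcone while base is present.
- Fallback: form the acetals without base. Setting out from 1, dimethoxymethane with P2O5 in CHCl3 at room temperature (acid-mediated acetal exchange, driven by removal of methanol) should protect the same two phenols and return to the route at 2 without any new intermediate (F0); flavanones hold their configuration better in acid than in base.

Step 19.
- What may go wrong: incomplete cleavage of seven acetals; ionisation of C2–O1 or C2′–O1′; electrophilic closure of the stilbene onto ring C if the medium becomes too acidic; air oxidation of the polyphenol.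
- Fallback: split the deprotection into a protecting-group exchange and a fluoride step. Setting out from 30, Et3SiOTf/2,2′-bipyridyl converts each aryl MOM ether into an aryl triethylsilyl ether, giving the heptakis(triethylsilyl) ether of trans-diptoindonesin B F7, which can be purified. Et3N·3HF (or Bu4NF buffered with AcOH) then frees the phenols under nearly neutral conditions and returns to the route at 31.

Further compounds

F1 | step 4 | methyl (2S,3S)-6-hydroxy-2-(4-hydroxyphenyl)-4-(trifluoromethanesulfonyloxy)-2,3-dihydrobenzofuran-3-carboxylate | FC(F)(F)S(=O)(=O)Oc1cc(O)cc2c1[C@H](C(=O)OC)[C@@H](c1ccc(O)cc1)O2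
F2 | step 18 | {(2S,3S)-3-[3,5-bis(methoxymethoxy)phenyl]-6-(methoxymethoxy)-2-[4-(methoxymethoxy)phenyl]-2,3-dihydrobenzofuran-4-yl}lithium | [Li]c1cc(OCOC)cc2c1[C@H](c1cc(OCOC)cc(OCOC)c1)[C@@H](c1ccc(OCOC)cc1)O2
F3 | step 18 | {(2S,3S)-3-[3,5-bis(methoxymethoxy)phenyl]-6-(methoxymethoxy)-2-[4-(methoxymethoxy)phenyl]-2,3-dihydrobenzofuran-4-yl}zinc chloride | Cl[Zn]c1cc(OCOC)cc2c1[C@H](c1cc(OCOC)cc(OCOC)c1)[C@@H](c1ccc(OCOC)cc1)O2
F4 | step 8 | 1-iodo-3,5-bis(methoxymethoxy)benzene | COCOc1cc(I)cc(OCOC)c1
F5 | step 3 | 5-hydroxy-7-(methoxymethoxy)-2-[4-(methoxymethoxy)phenyl]-3-(trifluoroacetyl)chroman-4-one (C2 as in 2; C3 undefined) | Oc1cc(OCOC)cc2c1C(=O)C(C(=O)C(F)(F)F)[C@@H](c1ccc(OCOC)cc1)O2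
F6 | step 3 | (2R)-3-diazo-5-hydroxy-7-(methoxymethoxy)-2-[4-(methoxymethoxy)phenyl]chroman-4-one | Oc1cc(OCOC)cc2c1C(=O)C(=[N+]=[N-])[C@@H](c1ccc(OCOC)cc1)O2
F0 | step 1 | none | none
F7 | step 19 | heptakis(triethylsilyl) ether of trans-diptoindonesin B | CC[Si](CC)(CC)Oc1ccc([C@H]2Oc3ccc(/C=C/c4cc(O[Si](CC)(CC)CC)cc(O[Si](CC)(CC)CC)c4)cc3[C@@H]2c2cc(O[Si](CC)(CC)CC)cc3c2[C@H](c2cc(O[Si](CC)(CC)CC)cc(O[Si](CC)(CC)CC)c2)[C@@H](c2ccc(O[Si](CC)(CC)CC)cc2)O3)cc1
A1 | alternative 1 | methyl 7-[(2S,3S)-5-bromo-2-(4-(methoxymethoxy)phenyl)-2,3-dihydrobenzofuran-3-yl]-3,5,7-trioxoheptanoate | COCOc1ccc([C@H]2Oc3ccc(Br)cc3[C@@H]2C(=O)CC(=O)CC(=O)CC(=O)OC)cc1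
A2 | alternative 1 | methyl 2,4-dihydroxy-6-[(2S,3S)-5-bromo-2-(4-(methoxymethoxy)phenyl)-2,3-dihydrobenzofuran-3-yl]benzoate | COCOc1ccc([C@H]2Oc3ccc(Br)cc3[C@@H]2c2cc(O)cc(O)c2C(=O)OC)cc1
A3 | alternative 2 | 4-(1,3-dioxolan-2-yl)-6-(methoxymethoxy)benzofuran | COCOc1cc(C2OCCO2)c2ccoc2c1
A4 | alternative 2 | 2-[4-(methoxymethoxy)phenyl]-4,4,5,5-tetramethyl-1,3,2-dioxaborolane | COCOc1ccc(cc1)B1OC(C)(C)C(C)(C)O1
A5 | alternative 2 | 3,5-bis(methoxymethoxy)phenyl trifluoromethanesulfonate | COCOc1cc(OCOC)cc(OS(=O)(=O)C(F)(F)F)c1
A6 | alternative 2 | 2-{(2S,3S)-3-[3,5-bis(methoxymethoxy)phenyl]-4-(1,3-dioxolan-2-yl)-6-(methoxymethoxy)-2-[4-(methoxymethoxy)phenyl]-2,3-dihydrobenzofuran-2-yl}-4,4,5,5-tetramethyl-1,3,2-dioxaborolane (aryl groups trans, boronate cis to the C3′ aryl group) | O1CCOC1c1cc(OCOC)cc2c1[C@H](c1cc(OCOC)cc(OCOC)c1)[C@@](B1OC(C)(C)C(C)(C)O1)(c1ccc(OCOC)cc1)O2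
A7 | alternative 3 | 4-{(E)-2-[3,5-bis(methoxymethoxy)phenyl]ethenyl}-2-[{(2S,3S)-3-[3,5-bis(methoxymethoxy)phenyl]-6-(methoxymethoxy)-2-[4-(methoxymethoxy)phenyl]-2,3-dihydrobenzofuran-4-yl}(4-methylphenylsulfonyl)methyl]phenol (sulfone carbon undefined) | Cc1ccc(cc1)S(=O)(=O)C(c1cc(/C=C/c2cc(OCOC)cc(OCOC)c2)ccc1O)c1cc(OCOC)cc2c1[C@H](c1cc(OCOC)cc(OCOC)c1)[C@@H](c1ccc(OCOC)cc1)O2
A8 | alternative 3 | heptakis(methoxymethyl) ether of trans-diptoindonesin B (identical with 30) | COCOc1ccc([C@H]2Oc3ccc(/C=C/c4cc(OCOC)cc(OCOC)c4)cc3[C@@H]2c2cc(OCOC)cc3c2[C@H](c2cc(OCOC)cc(OCOC)c2)[C@@H](c2ccc(OCOC)cc2)O3)cc1
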